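A direct plan would make the ring B salicylate A1 (methyl 2-hydroxy-4-methoxy-6-pentanoylbenzoate) and alkylate its phenoxide with 4-chloro-3-pentylcyclobut-2-en-1-one A2 to give the cyclobutenyl ether A3.
It would then grow ring A on the ether oxygen by thermal benzannulation of A3 with (triisopropylsilyloxy)acetylene A4, and desilylate.
Weak point one would be the displacement of chloride from A2 by the phenoxide: this C–O bond formation has no counterpart, A2 would come from a partial dechlorination that is hard to stop, and the whole plan would hang on it.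
Weak point two would be the benzannulation that builds ring A: it would run late, at 80–110 °C, on a keto ester, would need the right sense of ring opening and of alkyne addition, and would consume a labile terminal siloxyalkyne that costs two steps of its own.
Weak point three would be the run-up to A1: six linear steps of oxidation-state and protecting-group changes (carbinol, lactone, keto acid, ester, demethylation) for a trisubstituted benzoate would form no bond of the core.

**Retrosynthetic overview**

Ring A is the pentylresorcinol ring (C1 ether carbon, C2 and C4 hydroxyls, C6 pentyl); ring B is the benzoate ring (C1 ester-bearing, C2 aryloxy, C4 methoxy, C6 pentanoyl).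
The ester carbon on C1 of ring B beside the ether oxygen on C2, and the hydroxyls ortho (C2) and para (C4) to the ether carbon C1 of ring A, are the pattern left when a 2,4'-dihydroxybenzophenone is oxidised to a spiro grisadienedione and opened by methanol, as on the path from benzophenones to fungal diphenyl ethers.
Key disconnection: the ether bond O(ring B C2)–C1(ring A) and the methyl ester are made together from the ketone bond C(=O)–C1(ring A) of (2,4-dihydroxy-6-pentylphenyl)(2-hydroxy-4-methoxy-6-pentanoylphenyl)methanone, the aryl group moving from carbon to oxygen.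
The benzophenone comes from a 3-arylphthalide: lithiated olivetol dibenzyl ether adds to methyl 2-formyl-3,5-dimethoxybenzoate, n-butyllithium turns the lactone carbonyl into the pentanoyl group, and oxidation gives the 1,2-diacylbenzene.
Both benzene rings are bought as such, and the only ring closed is the transient five-membered spiro furanone of the key step, so no cyclobutenone, siloxyalkyne or thermal benzannulation is needed; every stereocentre on the way is racemic and is erased before the end.

Key step: step 8

Step 1
Reactants: 1 methyl 3,5-dimethoxybenzoate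
Product: 3 methyl 2-formyl-3,5-dimethoxybenzoate, via iminium salt 2 (not isolated)
Conditions: POCl3 (3 equiv), DMF, 0 to 90 °C; then H2O
Reagents that add atoms: N,N-dimethylformamide, CN(C)C=O; water, O
Why: Vilsmeier–Haack formylation, in which the chloroiminium ion attacks para to one methoxy group and ortho to the other, beside the ester, since the site between the two methoxy groups is the more crowded, and water hydrolyses iminium salt 2 to the aldehyde.

Step 2
Reactants: 4 olivetol (5-pentylbenzene-1,3-diol)
Product: 5 1,3-bis(benzyloxy)-5-pentylbenzene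
Conditions: BnBr (2.2 equiv), K2CO3, DMF, 60 °C
Reagents that add atoms: benzyl bromide, BrCc1ccccc1
Why: Williamson ether synthesis on both phenols gives benzyl ethers that survive the organolithium steps and are removed later together with the one methyl ether that has to go.

Step 3
Reactants: 5 1,3-bis(benzyloxy)-5-pentylbenzene
Product: 6 1,5-bis(benzyloxy)-2-bromo-3-pentylbenzene
Conditions: NBS (1.0 equiv), MeCN, 0 °C
Reagents that add atoms: N-bromosuccinimide, O=C1CCC(=O)N1Br
Why: Electrophilic aromatic bromination with NBS in a polar solvent goes para to one benzyloxy group and ortho to the other, next to the pentyl chain, because the site between the two ether groups is more crowded, as is established for 3,5-dialkoxyalkylbenzenes.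

Step 4
Reactants: 6 1,5-bis(benzyloxy)-2-bromo-3-pentylbenzene; 3 methyl 2-formyl-3,5-dimethoxybenzoate
Product: 9 (±)-3-[2,4-bis(benzyloxy)-6-pentylphenyl]-4,6-dimethoxy-2-benzofuran-1(3H)-one, via aryllithium 7 (not isolated), via lithium alkoxide 8 (not isolated)
Conditions: t-BuLi (2.0 equiv), THF, −78 °C; then 3, −78 °C to rt; aq NH4Cl
Reagents that add atoms: none
Why: Bromine–lithium exchange gives aryllithium 7, which adds to the aldehyde of 3 much faster than to its ester (1,2-addition), and alkoxide 8 closes on the neighbouring methyl ester to the five-membered lactone, so that the future ester carbon sits between the oxygen-bearing carbon and the future pentanoyl carbon of ring B, while the new stereocentre is racemic and is oxidised away in step 6.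

Step 5
Reactants: 9 (±)-3-[2,4-bis(benzyloxy)-6-pentylphenyl]-4,6-dimethoxy-2-benzofuran-1(3H)-one; 10 n-butyllithium
Product: 11 3-[2,4-bis(benzyloxy)-6-pentylphenyl]-1-butyl-4,6-dimethoxy-1,3-dihydro-2-benzofuran-1-ol (lactol, mixture of diastereomers)
Conditions: n-BuLi (1.1 equiv), THF, −78 °C; aq NH4Cl at −78 °C
Reagents that add atoms: n-butyllithium (10), CCCC[Li]
Why: Addition of an organolithium reagent to a lactone stops at the lithium lactolate at −78 °C, so one butyl group enters at the lactone carbonyl carbon, which lies beside the unsubstituted ring position and becomes the pentanoyl carbon, and the hemiketal centre is of no consequence.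

Step 6
Reactants: 11 3-[2,4-bis(benzyloxy)-6-pentylphenyl]-1-butyl-4,6-dimethoxy-1,3-dihydro-2-benzofuran-1-ol
Product: 13 [2,4-bis(benzyloxy)-6-pentylphenyl](2,4-dimethoxy-6-pentanoylphenyl)methanone, via hydroxy ketone 12 (not isolated)
Conditions: Dess–Martin periodinane (1.5 equiv), pyridine, CH2Cl2, rt
Reagents that add atoms: none
Why: Lactol 11 is in ring–chain equilibrium with hydroxy ketone 12, whose secondary diarylmethanol is oxidised by the Dess–Martin reagent (alcohol oxidation, the usual way from phthalide-derived lactols to 1,2-diacylbenzenes), which removes both stereocentres.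

Step 7
Reactants: 13 [2,4-bis(benzyloxy)-6-pentylphenyl](2,4-dimethoxy-6-pentanoylphenyl)methanone
Product: 14 (2,4-dihydroxy-6-pentylphenyl)(2-hydroxy-4-methoxy-6-pentanoylphenyl)methanone
Conditions: BCl3 (6 equiv), C6HMe5 (6 equiv), CH2Cl2, −78 to 0 °C; then H2O
Reagents that add atoms: none
Why: BCl3 cleaves the two benzyl ethers, the benzyl cations being trapped by pentamethylbenzene, and the one methyl ether that chelates to the diaryl ketone carbonyl group (chelation-controlled ortho-demethylation), while the C4 methoxy group of ring B, para to that carbonyl group and without a neighbouring carbonyl oxygen, stays.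

Step 8
Reactants: 14 (2,4-dihydroxy-6-pentylphenyl)(2-hydroxy-4-methoxy-6-pentanoylphenyl)methanone
Product: 16 methyl 2-(2,4-dihydroxy-6-pentylphenoxy)-4-methoxy-6-pentanoylbenzoate (target), via grisadienedione 15 (not isolated)
Conditions: PhI(OAc)2 (1.0 equiv), MeCN, −20 °C, argon; then MeOH, Et3N (3 equiv), 0 °C to rt; aq NH4Cl
Reagents that add atoms: methanol, CO
Why: Trivalent iodine oxidises the more electron-rich ring A (two hydroxyls and an alkyl group, against the pentanoyl-deactivated ring B) by two electrons, and the ring B hydroxyl, which the ketone bridge holds over C1 of ring A, attacks that carbon, para to the C4 hydroxyl and ortho to the C2 hydroxyl, to close the five-membered furanone ring of spirodienone 15 (5-exo closure onto the ipso carbon); this is the oxidative phenol coupling by which 2,4'-dihydroxybenzophenones are known to give grisadienediones. The ether C–O bond can form only at C1 of ring A, because the other activated carbons (C3, C5) cannot be reached through a five-membered ring. In 15 the furanone carbonyl carbon and the dienone system meet at the quaternary spiro carbon, so methanol with triethylamine cleaves the C(=O)–C(spiro) bond by retro-Claisen fragmentation, driven by the return of ring A to a benzene ring, which leaves the carbonyl carbon as the open methyl ester on ring B and the dienone oxygens as the C2 and C4 hydroxyls of ring A; this is the known solvolytic opening of grisadienediones to diaryl ethers. The spiro carbon of 15 is the only new stereocentre, it is racemic and it disappears on aromatisation. The selectivity needed is oxidation before fragmentation: one equivalent of oxidant is consumed in a non-nucleophilic solvent while ring A is masked as the dienone, so the oxidation-sensitive hydroxyquinol ether 16 appears only when no oxidant is left, and triethylamine in methanol is too weak a base to condense the pentanoyl enolate onto the new ester.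

**Compound list**

1 | methyl 3,5-dimethoxybenzoate | COC(=O)c1cc(OC)cc(OC)c1 | starting material
2 | N-{[2,4-dimethoxy-6-(methoxycarbonyl)phenyl]methylidene}-N-methylmethanaminium chloride (aryl iminium salt) | COC(=O)c1cc(OC)cc(OC)c1C=[N+](C)C.[Cl-] | intermediate
3 | methyl 2-formyl-3,5-dimethoxybenzoate | COC(=O)c1cc(OC)cc(OC)c1C=O | intermediate
4 | olivetol (5-pentylbenzene-1,3-diol) | CCCCCc1cc(O)cc(O)c1 | starting material
5 | 1,3-bis(benzyloxy)-5-pentylbenzene | CCCCCc1cc(OCc2ccccc2)cc(OCc2ccccc2)c1 | intermediate
6 | 1,5-bis(benzyloxy)-2-bromo-3-pentylbenzene | CCCCCc1cc(OCc2ccccc2)cc(OCc2ccccc2)c1Br | intermediate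
7 | [2,4-bis(benzyloxy)-6-pentylphenyl]lithium | CCCCCc1cc(OCc2ccccc2)cc(OCc2ccccc2)c1[Li] | intermediate
8 | lithium (±)-[2,4-bis(benzyloxy)-6-pentylphenyl][2,4-dimethoxy-6-(methoxycarbonyl)phenyl]methanolate | CCCCCc1cc(OCc2ccccc2)cc(OCc2ccccc2)c1C(O[Li])c1c(OC)cc(OC)cc1C(=O)OC | intermediate
9 | (±)-3-[2,4-bis(benzyloxy)-6-pentylphenyl]-4,6-dimethoxy-2-benzofuran-1(3H)-one | CCCCCc1cc(OCc2ccccc2)cc(OCc2ccccc2)c1C1OC(=O)c2cc(OC)cc(OC)c21 | intermediate
10 | n-butyllithium | CCCC[Li] | starting material
11 | 3-[2,4-bis(benzyloxy)-6-pentylphenyl]-1-butyl-4,6-dimethoxy-1,3-dihydro-2-benzofuran-1-ol (lactol, mixture of diastereomers) | CCCCCc1cc(OCc2ccccc2)cc(OCc2ccccc2)c1C1OC(O)(CCCC)c2cc(OC)cc(OC)c21 | intermediate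
12 | (±)-1-(2-{[2,4-bis(benzyloxy)-6-pentylphenyl](hydroxy)methyl}-3,5-dimethoxyphenyl)pentan-1-one (open hydroxy ketone form of 11) | CCCCCc1cc(OCc2ccccc2)cc(OCc2ccccc2)c1C(O)c1c(OC)cc(OC)cc1C(=O)CCCC | intermediate
13 | [2,4-bis(benzyloxy)-6-pentylphenyl](2,4-dimethoxy-6-pentanoylphenyl)methanone | CCCCCc1cc(OCc2ccccc2)cc(OCc2ccccc2)c1C(=O)c1c(OC)cc(OC)cc1C(=O)CCCC | intermediate
14 | (2,4-dihydroxy-6-pentylphenyl)(2-hydroxy-4-methoxy-6-pentanoylphenyl)methanone | CCCCCc1cc(O)cc(O)c1C(=O)c1c(O)cc(OC)cc1C(=O)CCCC | intermediate
15 | (±)-2'-hydroxy-6-methoxy-4-pentanoyl-6'-pentyl-3H-spiro[1-benzofuran-2,1'-cyclohexa-2',5'-diene]-3,4'-dione (grisadienedione) | CCCCCC1=CC(=O)C=C(O)C12Oc1cc(OC)cc(C(=O)CCCC)c1C2=O | intermediate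
16 | methyl 2-(2,4-dihydroxy-6-pentylphenoxy)-4-methoxy-6-pentanoylbenzoate | CCCCCc1cc(O)cc(O)c1Oc1cc(OC)cc(C(=O)CCCC)c1C(=O)OC | target

**Step count and risks**

Total step count: 8. Longest linear sequence: 7 (steps 2 to 8, from olivetol).

Steps most likely to fail:

Step 8. The oxidation may dearomatise ring B instead of ring A, the oxidised ring may be captured by acetate instead of the ring B hydroxyl, or the hydroxyquinol ether may be over-oxidised once it is set free. The fallback gives up the oxidative aryl shift and makes the ether bond by copper-mediated Ullmann coupling; it sets out from bromide 6. Coupling of 6 (CuI, picolinic acid, K3PO4, DMSO, 90 °C) with an excess of methyl 2,6-dihydroxy-4-methoxybenzoate F1 (from commercial methyl 2,4,6-trihydroxybenzoate by methylation of its only non-chelated hydroxyl, Me2SO4, K2CO3, acetone) should give methyl 2-[2,4-bis(benzyloxy)-6-pentylphenoxy]-6-hydroxy-4-methoxybenzoate F2. Triflation (Tf2O, pyridine, CH2Cl2) would give methyl 2-[2,4-bis(benzyloxy)-6-pentylphenoxy]-4-methoxy-6-{[(trifluoromethyl)sulfonyl]oxy}benzoate F3. Carbonylative Stille coupling (Bu4Sn, CO, PdCl2(PPh3)2, LiCl, DMF, 90 °C) would install the pentanoyl group and give methyl 2-[2,4-bis(benzyloxy)-6-pentylphenoxy]-4-methoxy-6-pentanoylbenzoate F4. Debenzylation (BCl3, C6HMe5, CH2Cl2, −78 °C) comes back to the route at target 16.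

Step 5. n-Butyllithium may remove the doubly benzylic proton at C3 of the lactone instead of adding to the carbonyl group, or a second addition may follow opening of the lactolate. The fallback replaces the direct addition by acyl substitution on a Weinreb amide; it sets out from lactone 9. Ring opening with Me2AlN(OMe)Me (from Me3Al and MeNH(OMe)·HCl, CH2Cl2, 0 °C) should give (±)-2-{[2,4-bis(benzyloxy)-6-pentylphenyl](hydroxy)methyl}-N,3,5-trimethoxy-N-methylbenzamide F5. Immediate Dess–Martin oxidation would give 2-[2,4-bis(benzyloxy)-6-pentylbenzoyl]-N,3,5-trimethoxy-N-methylbenzamide F6. Addition of n-BuMgCl (THF, 0 °C) to the amide, the crowded diaryl ketone being left alone, comes back to the route at diketone 13.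

Step 7. The Lewis acid may close the pentanoyl enol onto the neighbouring diaryl ketone by aldol reaction, transfer benzyl groups to ring A, or cleave the second methyl ether. The fallback separates the two deprotections into orthogonal operations; it sets out from diketone 13. Hydrogenolysis (H2, Pd(OH)2/C, EtOAc, rt) should give (2,4-dihydroxy-6-pentylphenyl)(2,4-dimethoxy-6-pentanoylphenyl)methanone F7. Chelation-controlled nucleophilic demethylation of the methoxy group ortho to the diaryl ketone (MgI2 etherate, toluene, 80 °C) comes back to the route at benzophenone 14.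

**Further compounds**

F1 | step 8 | methyl 2,6-dihydroxy-4-methoxybenzoate | COC(=O)c1c(O)cc(OC)cc1O
F2 | step 8 | methyl 2-[2,4-bis(benzyloxy)-6-pentylphenoxy]-6-hydroxy-4-methoxybenzoate | CCCCCc1cc(OCc2ccccc2)cc(OCc2ccccc2)c1Oc1cc(OC)cc(O)c1C(=O)OC
F3 | step 8 | methyl 2-[2,4-bis(benzyloxy)-6-pentylphenoxy]-4-methoxy-6-{[(trifluoromethyl)sulfonyl]oxy}benzoate | CCCCCc1cc(OCc2ccccc2)cc(OCc2ccccc2)c1Oc1cc(OC)cc(OS(=O)(=O)C(F)(F)F)c1C(=O)OC
F4 | step 8 | methyl 2-[2,4-bis(benzyloxy)-6-pentylphenoxy]-4-methoxy-6-pentanoylbenzoate | CCCCCc1cc(OCc2ccccc2)cc(OCc2ccccc2)c1Oc1cc(OC)cc(C(=O)CCCC)c1C(=O)OC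
F5 | step 5 | (±)-2-{[2,4-bis(benzyloxy)-6-pentylphenyl](hydroxy)methyl}-N,3,5-trimethoxy-N-methylbenzamide | CCCCCc1cc(OCc2ccccc2)cc(OCc2ccccc2)c1C(O)c1c(OC)cc(OC)cc1C(=O)N(C)OC
F6 | step 5 | 2-[2,4-bis(benzyloxy)-6-pentylbenzoyl]-N,3,5-trimethoxy-N-methylbenzamide | CCCCCc1cc(OCc2ccccc2)cc(OCc2ccccc2)c1C(=O)c1c(OC)cc(OC)cc1C(=O)N(C)OC
F7 | step 7 | (2,4-dihydroxy-6-pentylphenyl)(2,4-dimethoxy-6-pentanoylphenyl)methanone | CCCCCc1cc(O)cc(O)c1C(=O)c1c(OC)cc(OC)cc1C(=O)CCCC
A1 | direct plan | methyl 2-hydroxy-4-methoxy-6-pentanoylbenzoate | CCCCC(=O)c1cc(OC)cc(O)c1C(=O)OC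
A2 | direct plan | (±)-4-chloro-3-pentylcyclobut-2-en-1-one | CCCCCC1=CC(=O)C1Cl
A3 | direct plan | (±)-methyl 4-methoxy-2-[(4-oxo-2-pentylcyclobut-2-en-1-yl)oxy]-6-pentanoylbenzoate | CCCCCC1=CC(=O)C1Oc1cc(OC)cc(C(=O)CCCC)c1C(=O)OC
A4 | direct plan | (triisopropylsilyloxy)acetylene | C#CO[Si](C(C)C)(C(C)C)C(C)C
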